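**Assumptions (one line each).** (4R,6R)-Actinol is taken as commercially available; it is the Roche carotenoid building block made from ketoisophorone. The Step 8 cyclization is assumed to give the natural C10 configuration: the 2α-OTBS group sits equatorial, which places the 4β-methyl axial, and the tether then closes on the α face.

## Retrosynthetic overview
1. The C12–C13 bond and the succinimide come from an Evans syn-aldol of the C12 aldehyde 27 with acyl oxazolidinone 5, followed by imide closure.
2. The 6-oxo-8(17)-ene acid 24 comes from a tandem E1cB/deconjugation of 2α-chloro-6-oxosclareolide 23. The C6 ketone comes from a steroid-type hydroboration of the Δ5-lactone, and the 2α-Cl comes from ketone reduction followed by Appel inversion.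
3. Key step: an allylic-cation/olefin bicyclization with lactonization of the monocyclic allylic alcohol 16. It closes ring B and sets C10 (quaternary), C9 and C8 in one step, steered by the C2 stereocentre.
4. Compound 16 comes from (4R,6R)-actinol (chiral pool ring A with the C2 oxygen) by enol triflate formation, formylation, methallyl addition and cross-metathesis.

Ring order: ring A (chiral pool), then ring B plus the lactone in one cationic step, then the imide last.

## Route

**Step 1**
Reactants: 1 succinic anhydride; 2 allyl alcohol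
Product: 3 mono-allyl succinate
Conditions: Et3N, DMAP (cat.), CH2Cl2, rt
Reagents that add atoms: none
Why: Anhydride alcoholysis gives the mono-ester acid, which is the C13–C16 fragment; no stereocentres are involved.

**Step 2**
Reactants: 3 mono-allyl succinate; 4 (R)-4-benzyloxazolidin-2-one
Product: 5 (R)-N-(4-allyloxy-4-oxobutanoyl)-4-benzyloxazolidin-2-one
Conditions: (i) PivCl, Et3N, THF, –20 °C; (ii) lithiated 4 (n-BuLi, THF, –78 °C), added to the mixed anhydride, then to 0 °C
Reagents that add atoms: none
Why: Evans acylation via the mixed pivalic anhydride; the (R)-auxiliary later dictates C12/C13.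

**Step 3**
Reactants: 6 (4R,6R)-actinol; 7 TBSCl
Product: 8 TBS ether
Conditions: TBSCl, imidazole, DMF, rt
Reagents that add atoms: TBSCl, CC(C)(C)[Si](C)(C)Cl
Why: Standard silyl protection; the C2 stereocentre is carried unchanged.

**Step 4**
Reactants: 8; 9 Tf2O
Product: 10 vinyl triflate
Conditions: Tf2O, 2,6-di-tert-butyl-4-methylpyridine, CH2Cl2, 0 °C to rt
Reagents that add atoms: Tf2O, O=S(=O)(C(F)(F)F)OS(=O)(=O)C(F)(F)F
Why: Enol triflation of a hindered ketone. C4 is quaternary, so enolization can only occur toward C10, giving the tetrasubstituted triflate. This destroys the C10 centre, so only C2 remains.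

**Step 5**
Reactants: 10; 11 CO
Product: 12 aldehyde (cyclocitral-type)
Conditions: Pd(PPh3)4 (5 mol%), LiCl, Bu3SnH, CO (1 atm), THF, 50 °C
Reagents that add atoms: carbon monoxide, [C-]#[O+]
Why: Pd-catalyzed reductive carbonylation (Stille formylation) of a vinyl triflate installs C6.

**Step 6**
Reactants: 12; 13 methallylmagnesium chloride
Product: 14 homoallylic alcohol (mixture at C6)
Conditions: THF, –78 °C to 0 °C
Reagents that add atoms: methallylmagnesium chloride, C=C(C)C[Mg]Cl
Why: Grignard 1,2-addition supplies C7, C8 and C17. The C6 epimers converge in Step 8 because the allylic cation removes that stereocentre.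

**Step 7**
Reactants: 14; 15 tert-butyl but-3-enoate
Product: 16 (E)-trisubstituted alkene ester
Conditions: Hoveyda–Grubbs II (5 mol%), p-benzoquinone (10 mol%), CH2Cl2, 40 °C
Reagents that add atoms: tert-butyl but-3-enoate, C=CCC(=O)OC(C)(C)C
Why: Cross-metathesis of the 1,1-disubstituted methallyl alkene installs C9/C11/C12 with the E geometry needed for a chair-like cyclization.

**Step 8**
Reactants: 16
Product: 17 2α-OTBS-Δ5-sclareolide
Conditions: SnCl4 (1.2 equiv), CH2Cl2, –78 to –40 °C
Reagents that add atoms: none (loses H2O and isobutene)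
Why: The Lewis acid ionizes the allylic alcohol to a C6–C5–C10 allyl cation. The E-alkene attacks C10 through its C9 terminus (6-endo), and the resulting tertiary C8 cation is captured by the tert-butyl ester to give the trans-fused lactone with loss of isobutene. C10 and C9 are set by chair-like approach anti to the axial 4β-Me, which is favoured by the equatorial 2α-OTBS, and the lactone closes on the α face.
Proposed new method: allylic-cation/olefin bicyclization terminated by lactonization, on a preformed 4,4-dimethyl ring A carrying a 2α-OR stereocontrol element. The closest known reactions are the homofarnesic acid to sclareolide cyclization and allylic-alcohol-initiated cation–olefin cyclizations.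

**Step 9**
Reactants: 17
Product: 18 2α-hydroxy-Δ5-sclareolide
Conditions: HF·pyridine, THF/pyridine, rt
Reagents that add atoms: none
Why: Desilylation; this is the first stage of the C2 inversion.

**Step 10**
Reactants: 18
Product: 19 2-oxo-Δ5-sclareolide
Conditions: Dess–Martin periodinane, NaHCO3, CH2Cl2, rt
Reagents that add atoms: none
Why: Alcohol oxidation; the Δ5 alkene and lactone are untouched.

**Step 11**
Reactants: 19
Product: 20 2β-hydroxy-Δ5-sclareolide (axial)
Conditions: L-Selectride, THF, –78 °C
Reagents that add atoms: none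
Why: Bulky hydride attacks from the open α face (equatorial approach). The β face is shielded by the 1,3-diaxial 4β-Me and 10β-Me, so the axial 2β-alcohol results.

**Step 12**
Reactants: 20
Product: 21 2α-chloro-Δ5-sclareolide
Conditions: PPh3, CCl4, NaHCO3, 1,2-dichloroethane, 70 °C
Reagents that add atoms: carbon tetrachloride, ClC(Cl)(Cl)Cl
Why: Appel SN2 on the axial alkoxyphosphonium; backside attack from the α face inverts C2 to give the equatorial 2α-Cl.

**Step 13**
Reactants: 21
Product: 22 2α-chloro-6α-hydroxysclareolide
Conditions: (i) 9-BBN dimer, THF, 65 °C; (ii) NaBO3·4H2O, THF/H2O, rt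
Reagents that add atoms: hydrogen peroxide (from perborate), OO
Why: Hydroboration of the Δ5 alkene occurs on the α face, with boron at the unhindered C6. This gives 5α-H and 6α-OH, the trans ring fusion, as in steroid Δ5 chemistry. It is done before the exocyclic alkene exists, so there is no competing alkene.

**Step 14**
Reactants: 22
Product: 23 2α-chloro-6-oxosclareolide
Conditions: Dess–Martin periodinane, NaHCO3, CH2Cl2, rt
Reagents that add atoms: none
Why: Oxidation to the C6 ketone; C5-H is α to it and so is thermodynamically trans.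

**Step 15**
Reactants: 23
Product: 24 2α-chloro-6-oxo-13,14,15,16-tetranorlabd-8(17)-en-12-oic acid
Conditions: LiHMDS (2.5 equiv), THF, –78 to –20 °C; then AcOH, –78 °C
Reagents that add atoms: none (the acid hydrogen comes from AcOH)
Why: The C7 enolate eliminates the β-carboxylate (E1cB) to give the Δ7-6-one and the C12 carboxylate. The second equivalent of base removes a γ-hydrogen from the C17 methyl to give the dienolate. Kinetic α-protonation at C7 then gives the β,γ-exocyclic methylene. The equatorial 2α-Cl cannot undergo E2 elimination.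
Proposed new method: tandem E1cB lactone opening and deconjugative protonation in one pot. The closest known reaction is deconjugation of enones via kinetic dienolate protonation.

**Step 16**
Reactants: 24; 25 ethanethiol
Product: 26 S-ethyl thioester
Conditions: EDC·HCl, DMAP, CH2Cl2, 0 °C to rt
Reagents that add atoms: ethanethiol, CCS
Why: Carbodiimide thioesterification, chemoselective over the hindered C6 ketone; this prepares for the Fukuyama reduction.

**Step 17**
Reactants: 26
Product: 27 C12 aldehyde
Conditions: Et3SiH, 10% Pd/C, acetone, rt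
Reagents that add atoms: none
Why: Fukuyama thioester reduction leaves the ketone, the exocyclic alkene and the secondary chloride intact.

**Step 18**
Reactants: 27; 5
Product: 28 Evans syn-aldol adduct (12S,13R)
Conditions: 5, Bu2BOTf, i-Pr2NEt, CH2Cl2, –78 to 0 °C; then 27, –78 to 0 °C; oxidative (H2O2/pH 7) workup
Reagents that add atoms: none beyond reactant 5
Why: The Z-boron enolate of the (R)-auxiliary gives the syn aldol with C13 (R) and C12 (S). The primary-alkyl aldehyde does not mismatch the auxiliary, and the auxiliary controls both new centres.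

**Step 19**
Reactants: 28; 29 TBSOTf
Product: 30 C12-OTBS ether
Conditions: TBSOTf, 2,6-lutidine, CH2Cl2, –78 °C
Reagents that add atoms: TBSOTf, CC(C)(C)[Si](C)(C)OS(=O)(=O)C(F)(F)F
Why: Protection prevents γ-lactonization onto the C15 acid and β-elimination later.

**Step 20**
Reactants: 30
Product: 31 carboxylic acid (C16)
Conditions: LiOH, H2O2, THF/H2O, 0 °C
Reagents that add atoms: hydrogen peroxide, OO; lithium hydroxide, [Li+].[OH-]
Why: LiOOH cleaves the exocyclic N-acyl carbonyl of the oxazolidinone and leaves the allyl ester; the auxiliary is recovered as compound 4.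

**Step 21**
Reactants: 31; 32 NH3
Product: 33 primary amide
Conditions: i-BuOCOCl, NMM, THF, –15 °C; then NH3 (0.5 M in dioxane)
Reagents that add atoms: ammonia, N
Why: Mixed-anhydride amidation; C13 is not epimerized under these mild conditions.

**Step 22**
Reactants: 33
Product: 34 acid (C15)
Conditions: Pd(PPh3)4 (5 mol%), morpholine, THF, rt
Reagents that add atoms: none
Why: Pd(0)-catalyzed allyl transfer to morpholine removes the allyl ester without touching the exocyclic alkene.

**Step 23**
Reactants: 34
Product: 35 TBS-protected imide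
Conditions: Ac2O, 80 °C
Reagents that add atoms: none
Why: The acid forms a mixed anhydride that the primary amide nitrogen attacks (5-exo), a cyclodehydration to the succinimide. The C13 and C12 configurations are retained under these non-basic conditions.

**Step 24**
Reactants: 35
Product: 36 Haterumaimide G
Conditions: HF·pyridine, THF/pyridine, rt
Reagents that add atoms: none
Why: Desilylation of the C12 ether gives the target; the ketone, methylene, chloride and imide survive.

## Compound list
1 | succinic anhydride | O=C1CCC(=O)O1 | starting material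
2 | allyl alcohol | C=CCO | starting material
3 | mono-allyl succinate | C=CCOC(=O)CCC(=O)O | intermediate
4 | (R)-4-benzyloxazolidin-2-one | O=C1N[C@H](Cc2ccccc2)CO1 | starting material
5 | (R)-N-(4-allyloxy-4-oxobutanoyl)-4-benzyloxazolidin-2-one | C=CCOC(=O)CCC(=O)N1[C@H](Cc2ccccc2)COC1=O | intermediate
6 | (4R,6R)-actinol | O=C1C(C)(C)C[C@H](O)C[C@H]1C | starting material
7 | TBSCl | CC(C)(C)[Si](C)(C)Cl | starting material
8 | (4R,6R)-4-(TBSO)-2,2,6-trimethylcyclohexanone | O=C1C(C)(C)C[C@H](O[Si](C)(C)C(C)(C)C)C[C@H]1C | intermediate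
9 | triflic anhydride | O=S(=O)(C(F)(F)F)OS(=O)(=O)C(F)(F)F | starting material
10 | (4R)-4-(TBSO)-2,6,6-trimethylcyclohex-1-enyl triflate | CC1=C(OS(=O)(=O)C(F)(F)F)C(C)(C)C[C@H](O[Si](C)(C)C(C)(C)C)C1 | intermediate
11 | carbon monoxide | [C-]#[O+] | starting material
12 | (4R)-4-(TBSO)-2,6,6-trimethylcyclohex-1-ene-1-carbaldehyde | CC1=C(C=O)C(C)(C)C[C@H](O[Si](C)(C)C(C)(C)C)C1 | intermediate
13 | methallylmagnesium chloride | C=C(C)C[Mg]Cl | starting material
14 | 1-[(4R)-4-(TBSO)-2,6,6-trimethylcyclohexenyl]-3-methylbut-3-en-1-ol (C6 epimers) | CC1=C(C(O)CC(C)=C)C(C)(C)C[C@H](O[Si](C)(C)C(C)(C)C)C1 | intermediate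
15 | tert-butyl but-3-enoate | C=CCC(=O)OC(C)(C)C | starting material
16 | tert-butyl (E)-6-hydroxy-6-[(4R)-4-(TBSO)-2,6,6-trimethylcyclohexenyl]-4-methylhex-3-enoate | CC1=C(C(O)C/C(C)=C/CC(=O)OC(C)(C)C)C(C)(C)C[C@H](O[Si](C)(C)C(C)(C)C)C1 | intermediate
17 | 2α-(TBSO)-Δ5-sclareolide | C[C@@]12CC=C3C(C)(C)C[C@H](O[Si](C)(C)C(C)(C)C)C[C@]3(C)[C@H]1CC(=O)O2 | intermediate
18 | 2α-hydroxy-Δ5-sclareolide | C[C@@]12CC=C3C(C)(C)C[C@H](O)C[C@]3(C)[C@H]1CC(=O)O2 | intermediate
19 | 2-oxo-Δ5-sclareolide | C[C@@]12CC=C3C(C)(C)CC(=O)C[C@]3(C)[C@H]1CC(=O)O2 | intermediate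
20 | 2β-hydroxy-Δ5-sclareolide | C[C@@]12CC=C3C(C)(C)C[C@@H](O)C[C@]3(C)[C@H]1CC(=O)O2 | intermediate
21 | 2α-chloro-Δ5-sclareolide | C[C@@]12CC=C3C(C)(C)C[C@H](Cl)C[C@]3(C)[C@H]1CC(=O)O2 | intermediate
22 | 2α-chloro-6α-hydroxysclareolide | C[C@@]12C[C@H](O)[C@H]3C(C)(C)C[C@H](Cl)C[C@]3(C)[C@H]1CC(=O)O2 | intermediate
23 | 2α-chloro-6-oxosclareolide | C[C@@]12CC(=O)[C@H]3C(C)(C)C[C@H](Cl)C[C@]3(C)[C@H]1CC(=O)O2 | intermediate
24 | 2α-chloro-6-oxo-13,14,15,16-tetranorlabd-8(17)-en-12-oic acid | C=C1CC(=O)[C@H]2C(C)(C)C[C@H](Cl)C[C@]2(C)[C@H]1CC(=O)O | intermediate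
25 | ethanethiol | CCS | starting material
26 | S-ethyl thioester of 24 | C=C1CC(=O)[C@H]2C(C)(C)C[C@H](Cl)C[C@]2(C)[C@H]1CC(=O)SCC | intermediate
27 | 2α-chloro-6-oxo-13,14,15,16-tetranorlabd-8(17)-en-12-al | C=C1CC(=O)[C@H]2C(C)(C)C[C@H](Cl)C[C@]2(C)[C@H]1CC=O | intermediate
28 | Evans syn-aldol adduct (12S,13R) | C=C1CC(=O)[C@H]2C(C)(C)C[C@H](Cl)C[C@]2(C)[C@H]1C[C@H](O)[C@@H](CC(=O)OCC=C)C(=O)N1[C@H](Cc2ccccc2)COC1=O | intermediate
29 | TBSOTf | CC(C)(C)[Si](C)(C)OS(=O)(=O)C(F)(F)F | starting material
30 | 12-OTBS aldol adduct | C=C1CC(=O)[C@H]2C(C)(C)C[C@H](Cl)C[C@]2(C)[C@H]1C[C@H](O[Si](C)(C)C(C)(C)C)[C@@H](CC(=O)OCC=C)C(=O)N1[C@H](Cc2ccccc2)COC1=O | intermediate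
31 | C16 acid, allyl ester | C=C1CC(=O)[C@H]2C(C)(C)C[C@H](Cl)C[C@]2(C)[C@H]1C[C@H](O[Si](C)(C)C(C)(C)C)[C@@H](CC(=O)OCC=C)C(=O)O | intermediate
32 | ammonia | N | starting material
33 | primary amide, allyl ester | C=C1CC(=O)[C@H]2C(C)(C)C[C@H](Cl)C[C@]2(C)[C@H]1C[C@H](O[Si](C)(C)C(C)(C)C)[C@@H](CC(=O)OCC=C)C(N)=O | intermediate
34 | amide acid (C15 acid) | C=C1CC(=O)[C@H]2C(C)(C)C[C@H](Cl)C[C@]2(C)[C@H]1C[C@H](O[Si](C)(C)C(C)(C)C)[C@@H](CC(=O)O)C(N)=O | intermediate
35 | TBS-protected imide | C=C1CC(=O)[C@H]2C(C)(C)C[C@H](Cl)C[C@]2(C)[C@H]1C[C@H](O[Si](C)(C)C(C)(C)C)[C@H]1CC(=O)NC1=O | intermediate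
36 | Haterumaimide G | C=C1CC(=O)[C@H]2C(C)(C)C[C@H](Cl)C[C@]2(C)[C@H]1C[C@H](O)[C@H]1CC(=O)NC1=O | target

## Totals
Total steps: 24, of which 2 prepare the side-chain acyl oxazolidinone. Longest linear sequence: 22 steps (Steps 3–24, from actinol).

## Three steps most likely to fail
1. **Step 8 (allylic-cation bicyclization/lactonization).** Risks are competing proton loss from the cation, E/Z erosion giving a C9 epimer, and the wrong C10 face giving the ent-series.
   - Fallback: change the mechanism to an intramolecular Majetich-type Sakurai conjugate allylation. Oxidize the C6 alcohol of 14 to the β-cyclogeranyl ketone, build a (2-silylmethyl)allyl tether at C7–C9, and cyclize with TiCl4. This forms the C9–C10 bond and the C8=C17 methylene directly, with C5 equilibrated thermodynamically to trans.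
2. **Step 13 (hydroboration of the very hindered Δ5 alkene next to C4 and C10 quaternary centres).** The alkene may be unreactive toward 9-BBN, or the lactone may be attacked.
   - Fallback: α-face epoxidation (mCPBA) of 21, then Cp2TiCl-mediated radical epoxide opening (Nugent–RajanBabu) with a 1,4-cyclohexadiene H-donor. The oxygen stays on C6, and C5 is equilibrated to the trans ring fusion after oxidation to the ketone.
3. **Step 15 (E1cB opening of the tertiary lactone with an equatorial C8–O, plus kinetic deconjugation).** The equatorial leaving group overlaps poorly with the enolate, and deprotonation at C9 would give the Δ8(9) isomer.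
   - Fallback: split into two steps, first a mild elimination to the isolated Δ7-enone acid, then photodeconjugation (hν, 350 nm, Et2O). γ-Hydrogen abstraction from C17 gives a photoenol that ketonizes at C7 to the β,γ-enone 24, avoiding base-mediated equilibration at C9.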